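**Retrosynthetic overview**

1. Target ⇐ desilylation of the C8 ester formed from the 8-alcohol and (Z)-4-silyloxy-2-methylbut-2-enoic acid (from 3-methylfuran-2(5H)-one); cis-1,10-epoxide ⇐ 8-OH-directed epoxidation; 8-OH ⇐ CBS reduction of a C8 ketone.
2. Ten-membered ring, cis-fused α-methylene lactone, 4Z-olefin and C3–O ⇐ two-carbon ring expansion (eight → ten) of a cyclooctenone carrying a 3-(bromomethyl)butenolide at C5 and a 3,4-epoxide: Barbier closure to a cyclobutanolate, then epoxide-terminated Grob fragmentation of the C5–C8 bond.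
3. That precursor ⇐ RCM of a 2-(bromomethyl)acrylate, hydroxyl-directed epoxidation, Sharpless kinetic resolution, and anti boron aldol of acrolein with 3,7-dimethylcycloocta-3,6-dienone.
4. The dienone ⇐ allylic oxidation and deconjugation of 1,5-dimethylcycloocta-1,5-diene ⇐ nickel-catalysed [4+4] dimerisation of isoprene.
5. Ring order: eight-membered carbocycle → 3,4-epoxide → butenolide → transient cyclobutane → ten-membered ring → 1,10-epoxide.

Assumption: the target is read as (1R,3S,6S,7R,8R,10S) with a 4Z olefin, a cis-1,10-epoxide and a cis-fused 6,12-lactone; "target locants" C1–C15 are germacranolide positions (C14 on C10, C15 on C4); isoprene, acrolein, 2-(bromomethyl)acrylic acid and 3-methylfuran-2(5H)-one are taken as commercial.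

**Step 1**
Reactants: 1 isoprene (2-methylbuta-1,3-diene), two molecules
Product: 2 (1Z,5Z)-1,5-dimethylcycloocta-1,5-diene
Conditions: Ni(C8H12)2 (bis(1,5-cyclooctadiene)nickel, zerovalent nickel, 1 mol%), tris(2-biphenylyl) phosphite, toluene, 60 °C; fractional distillation from the 1,6-dimethyl isomer
Reagents that add atoms: none
Why: Nickel-catalysed head-to-tail [4+4] cyclodimerisation of isoprene gives all ten carbons of C1–C5 and C8–C10 with both methyl groups on ring-cis trisubstituted olefins (no stereocentre).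

**Step 2**
Reactants: 2 (1Z,5Z)-1,5-dimethylcycloocta-1,5-diene
Product: 4 (3Z,6Z)-3,7-dimethylcycloocta-3,6-dien-1-one, via conjugated dienone 3 (not isolated)
Conditions: Rh2(C6H10NO)4 (dirhodium tetrakis(caprolactamate), 1 mol%), t-BuOOH (4 equiv), K2CO3, CH2Cl2, rt, to about 50% conversion; then DBU (0.2 equiv), benzene, rt; recovered 2 and 3 recycled
Reagents that add atoms: tert-butyl hydroperoxide, CC(C)(C)OO
Why: Radical allylic oxidation at the CH2 next to the unsubstituted olefin carbon (the two such CH2 groups are equivalent) gives enone 3, and base equilibration moves the double bond out of conjugation, the β,γ-isomer being favoured for eight-membered cis-enones, to give the symmetric ketone 4 (allylic oxidation, then deconjugation; no stereocentre).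

**Step 3**
Reactants: 4 (3Z,6Z)-3,7-dimethylcycloocta-3,6-dien-1-one; 5 acrolein (prop-2-enal)
Product: 7 rac-(2R*,3Z,6Z)-2-[(1R*)-1-hydroxyprop-2-en-1-yl]-3,7-dimethylcycloocta-3,6-dien-1-one, via boron dienolate 6 (not isolated)
Conditions: (c-C6H11)2BCl, Et3N, Et2O, −78 to 0 °C; 5, −78 °C; then H2O2, pH 7 buffer, MeOH, 0 °C
Reagents that add atoms: none
Why: Soft enolisation gives the ring-constrained E(O) boron dienolate, which adds through its α-carbon to the aldehyde via a Zimmerman–Traxler chair to give the anti aldol (C5/C6 relative configuration) as a racemate (boron aldol reaction).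

**Step 4**
Reactants: 7 racemic anti aldol
Product: 8 (2R,3Z,6Z)-2-[(1R)-1-hydroxyprop-2-en-1-yl]-3,7-dimethylcycloocta-3,6-dien-1-one
Conditions: Ti(OiPr)4 (0.15 equiv), D-(−)-diisopropyl tartrate (0.2 equiv), t-BuOOH (0.6 equiv), 4 Å MS, CH2Cl2, −20 °C, to 55% conversion
Reagents that add atoms: none
Why: Sharpless kinetic resolution of the secondary allylic alcohol: with the D-(−)-tartrate the (2S,1'S) enantiomer is epoxidised at its vinyl group and the (2R,1'R) enantiomer 8 is recovered, which fixes the absolute configuration of the later C6.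

**Step 5**
Reactants: 8 (2R,1'R) aldol
Product: 9 (2S,3R,4S,6Z)-3,4-epoxy-2-[(1R)-1-hydroxyprop-2-en-1-yl]-3,7-dimethylcyclooct-6-en-1-one
Conditions: VO(acac)2 (vanadyl bis(acetylacetonate), 5 mol%), t-BuOOH (1.2 equiv), CH2Cl2, 0 °C
Reagents that add atoms: tert-butyl hydroperoxide, CC(C)(C)OO
Why: Hydroxyl-directed epoxidation of the homoallylic alcohol delivers oxygen to the trisubstituted olefin on the ring face that carries the CH(OH) side chain, setting target C3 (S) and C4 (R), while the monosubstituted vinyl group and the undirected second ring olefin react more slowly.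

**Step 6**
Reactants: 9 epoxy alcohol; 10 2-(bromomethyl)acrylic acid
Product: 12 (2S,3R,4S,6Z)-2-[(1R)-1-{[2-(bromomethyl)prop-2-enoyl]oxy}prop-2-en-1-yl]-3,4-epoxy-3,7-dimethylcyclooct-6-en-1-one, via acid chloride 11 (not isolated)
Conditions: 10, (COCl)2, DMF (cat.), CH2Cl2, 0 °C to rt; then 9, 2,6-lutidine, CH2Cl2, −20 °C
Reagents that add atoms: none
Why: Acylation of the secondary alcohol by the acid chloride under a hindered weak base (no quaternisation at the allylic bromide, no β-elimination of the aldol ester) gives the metathesis precursor with all stereocentres untouched (esterification).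

**Step 7**
Reactants: 12 acrylate ester
Product: 13 (2S,3R,4S,6Z)-2-[(2R)-4-(bromomethyl)-5-oxo-2,5-dihydrofuran-2-yl]-3,4-epoxy-3,7-dimethylcyclooct-6-en-1-one
Conditions: second-generation Hoveyda–Grubbs catalyst (5 mol%), toluene (2 mM), 60 °C
Reagents that add atoms: none
Why: Ring-closing metathesis between the vinyl group and the 1,1-disubstituted acrylate closes the five-membered butenolide (C7=C11) with loss of ethene, leaving the trisubstituted ring olefin, the epoxide and the allylic bromide untouched.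

**Step 8**
Reactants: 13 butenolide bromide
Product: 16 (3S,6S,7S,1(10)Z,4Z)-3-(tert-butyldimethylsilyloxy)-8-oxogermacra-1(10),4,11(13)-trien-6,12-olide, via allylzinc bromide 14 (not isolated), via zinc cyclobutanolate 15 (not isolated)
Conditions: Zn dust (activated, 3 equiv), THF, 0 °C to rt; then 2,6-di-tert-butyl-4-methylpyridine, TBSOTf (1.2 equiv), −78 to −20 °C
Reagents that add atoms: tert-butyldimethylsilyl trifluoromethanesulfonate, CC(C)(C)[Si](C)(C)OS(=O)(=O)C(F)(F)F
Why: Proposed new method: zinc inserts into the allylic C–Br bond and the allylzinc 14 adds through its ring carbon C7 (γ-attack via a six-membered Zn–O transition state, as in intermolecular Barbier reactions of 3-(bromomethyl)butenolides) to the C8 ketone two atoms away, which can only give the cis-fused lactone/cyclobutane 15 and so sets C7 cis to C6; the silyl triflate then activates the epoxide oxygen and the strained C5–C8 bond, anti-periplanar to C4–O, breaks in an alkoxide-driven Grob fragmentation that gives the C8 ketone, the C4=C5 olefin as the Z isomer (C6 and the epoxide oxygen are cis on the eight-membered ring) and the C3 silyl ether with retention at C3; the closest known reactions are the indium-mediated two-carbon ring enlargement of 2-(4-bromobut-2-enyl) β-keto esters through cyclobutanols (retro-aldol opening) and the epoxy-alcohol Grob fragmentation, the new element being an epoxide-terminated fragmentation of a Barbier-derived cyclobutanolate that converts the eight- into the ten-membered ring.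

**Step 9**
Reactants: 16 C8 ketone
Product: 17 (3S,6S,7R,8R,1(10)Z,4Z)-3-(tert-butyldimethylsilyloxy)-8-hydroxygermacra-1(10),4,11(13)-trien-6,12-olide
Conditions: (S)-2-methyl-CBS-oxazaborolidine (0.2 equiv), catecholborane (1.5 equiv), toluene, −78 °C; MeOH quench
Reagents that add atoms: none
Why: Corey–Bakshi–Shibata reduction with C7 as the large and C9 as the small substituent gives the (8R)-alcohol (hydroxyl cis to the lactone) under reagent control, without 1,4-reduction of the α-methylene lactone.

**Step 10**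
Reactants: 17 (8R)-alcohol
Product: 18 (1R,3S,6S,7R,8R,10S,4Z)-3-(tert-butyldimethylsilyloxy)-1,10-epoxy-8-hydroxygermacra-4,11(13)-dien-6,12-olide
Conditions: VO(acac)2 (5 mol%), t-BuOOH (1.5 equiv), CH2Cl2, 0 °C
Reagents that add atoms: tert-butyl hydroperoxide, CC(C)(C)OO
Why: Hydroxyl-directed epoxidation from the homoallylic 8-OH places the oxygen on the same face of the Z-configured C1=C10 olefin to give the cis-epoxide (1R,10S), while the C4=C5 olefin (flanked by a silyl ether and the lactone oxygen) and the acrylate are not epoxidised.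

**Step 11**
Reactants: 19 3-methylfuran-2(5H)-one
Product: 22 (Z)-4-(tert-butyldimethylsilyloxy)-2-methylbut-2-enoic acid, via sodium carboxylate 20 (not isolated), via bis-silyl derivative 21 (not isolated)
Conditions: NaOH (1.0 equiv), H2O/MeOH, rt; evaporation; TBSCl (2.2 equiv), imidazole, DMF, rt; then AcOH/THF/H2O, 0 °C
Reagents that add atoms: sodium hydroxide, [Na+].[OH-]; tert-butyldimethylsilyl chloride, CC(C)(C)[Si](C)(C)Cl
Why: Saponification of the butenolide gives the hydroxy acid with the Z geometry fixed by the former ring, and bis-silylation followed by hydrolysis of the labile silyl ester leaves the O-silylated acid (lactone hydrolysis, silylation).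

**Step 12**
Reactants: 18 epoxy alcohol; 22 silyloxy acid
Product: 24 (1R,3S,6S,7R,8R,10S,4Z)-3-(tert-butyldimethylsilyloxy)-8-{[(Z)-4-(tert-butyldimethylsilyloxy)-2-methylbut-2-enoyl]oxy}-1,10-epoxygermacra-4,11(13)-dien-6,12-olide, via mixed anhydride 23 (not isolated)
Conditions: 22, 2,4,6-trichlorobenzoyl chloride, Et3N, toluene, rt; then 18, DMAP (0.3 equiv), 0 °C to rt
Reagents that add atoms: none
Why: Yamaguchi esterification acylates the only free hydroxyl (C8) at low temperature, so the Z-enoate is not isomerised and no stereocentre is touched.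

**Step 13**
Reactants: 24 bis-silyl ether
Product: 25 (1R,3S,6S,7R,8R,10S,4Z)-1,10-epoxy-3-hydroxy-8-{[(Z)-4-hydroxy-2-methylbut-2-enoyl]oxy}germacra-4,11(13)-dien-6,12-olide (target)
Conditions: TBAF (3 equiv), AcOH (3 equiv), THF, 0 °C to rt
Reagents that add atoms: none
Why: Acetic acid-buffered fluoride removes both silyl ethers without opening the epoxide, adding to the α-methylene lactone or migrating the ester (desilylation).

**Compound list**

1 | isoprene (2-methylbuta-1,3-diene) | C=CC(C)=C | starting material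
2 | (1Z,5Z)-1,5-dimethylcycloocta-1,5-diene | C/C1=C/CC/C(C)=C\CC1 | intermediate
3 | (2Z,6Z)-3,7-dimethylcycloocta-2,6-dien-1-one | C/C1=C/C(=O)C/C(C)=C\CC1 | intermediate
4 | (3Z,6Z)-3,7-dimethylcycloocta-3,6-dien-1-one | O=C1C/C(C)=C\C/C=C(/C)C1 | intermediate
5 | acrolein (prop-2-enal) | C=CC=O | starting material
6 | dicyclohexyl{[(1E,3Z,6Z)-3,7-dimethylcycloocta-1,3,6-trien-1-yl]oxy}borane (boron dienolate of 4) | C1/C(OB(C2CCCCC2)C2CCCCC2)=C\C(C)=C/C/C=C1/C | intermediate
7 | rac-(2R*,3Z,6Z)-2-[(1R*)-1-hydroxyprop-2-en-1-yl]-3,7-dimethylcycloocta-3,6-dien-1-one (anti aldol, racemate) | O=C1C/C(C)=C\C/C=C(/C)[C@@H]1[C@@H](C=C)O.O=C1C/C(C)=C\C/C=C(/C)[C@H]1[C@H](C=C)O | intermediate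
8 | (2R,3Z,6Z)-2-[(1R)-1-hydroxyprop-2-en-1-yl]-3,7-dimethylcycloocta-3,6-dien-1-one | O=C1C/C(C)=C\C/C=C(/C)[C@@H]1[C@@H](C=C)O | intermediate
9 | (2S,3R,4S,6Z)-3,4-epoxy-2-[(1R)-1-hydroxyprop-2-en-1-yl]-3,7-dimethylcyclooct-6-en-1-one (epoxide oxygen cis to the side chain) | O=C1C/C(C)=C\C[C@@H]2O[C@]2(C)[C@@H]1[C@@H](C=C)O | intermediate
10 | 2-(bromomethyl)acrylic acid | C=C(CBr)C(=O)O | starting material
11 | 2-(bromomethyl)acryloyl chloride | C=C(CBr)C(Cl)=O | intermediate
12 | (2S,3R,4S,6Z)-2-[(1R)-1-{[2-(bromomethyl)prop-2-enoyl]oxy}prop-2-en-1-yl]-3,4-epoxy-3,7-dimethylcyclooct-6-en-1-one | O=C1C/C(C)=C\C[C@@H]2O[C@]2(C)[C@@H]1[C@@H](C=C)OC(=O)C(=C)CBr | intermediate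
13 | (2S,3R,4S,6Z)-2-[(2R)-4-(bromomethyl)-5-oxo-2,5-dihydrofuran-2-yl]-3,4-epoxy-3,7-dimethylcyclooct-6-en-1-one | O=C1C/C(C)=C\C[C@@H]2O[C@]2(C)[C@@H]1[C@@H]1OC(=O)C(CBr)=C1 | intermediate
14 | allylzinc bromide of 13 (bromozinc on the butenolide CH2, stereocentres as in 13) | O=C1C/C(C)=C\C[C@@H]2O[C@]2(C)[C@@H]1[C@@H]1OC(=O)C(C[Zn]Br)=C1 | intermediate
15 | bromozinc alkoxide of the tricyclic cyclobutanol (cyclobutane C5–C6–C7–C8 cis-fused to the α-methylene lactone and to the eight-membered ring; (3S,4R)-epoxide and 1(10)Z olefin retained) | C=C1C(=O)O[C@H]2[C@H]3[C@@]4(C)O[C@H]4C/C=C(/C)C[C@@]3(O[Zn]Br)[C@@H]12 | intermediate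
16 | (3S,6S,7S,1(10)Z,4Z)-3-(tert-butyldimethylsilyloxy)-8-oxogermacra-1(10),4,11(13)-trien-6,12-olide | C=C1C(=O)O[C@H]2/C=C(/C)[C@@H](O[Si](C)(C)C(C)(C)C)C/C=C(/C)CC(=O)[C@@H]12 | intermediate
17 | (3S,6S,7R,8R,1(10)Z,4Z)-3-(tert-butyldimethylsilyloxy)-8-hydroxygermacra-1(10),4,11(13)-trien-6,12-olide | C=C1C(=O)O[C@H]2/C=C(/C)[C@@H](O[Si](C)(C)C(C)(C)C)C/C=C(/C)C[C@@H](O)[C@@H]12 | intermediate
18 | (1R,3S,6S,7R,8R,10S,4Z)-3-(tert-butyldimethylsilyloxy)-1,10-epoxy-8-hydroxygermacra-4,11(13)-dien-6,12-olide | C=C1C(=O)O[C@H]2/C=C(/C)[C@@H](O[Si](C)(C)C(C)(C)C)C[C@H]3O[C@@]3(C)C[C@@H](O)[C@@H]12 | intermediate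
19 | 3-methylfuran-2(5H)-one | CC1=CCOC1=O | starting material
20 | sodium (Z)-4-hydroxy-2-methylbut-2-enoate | [Na+].[O-]C(=O)/C(C)=C\CO | intermediate
21 | tert-butyldimethylsilyl (Z)-4-(tert-butyldimethylsilyloxy)-2-methylbut-2-enoate | CC(C)(C)[Si](C)(C)OC(=O)/C(C)=C\CO[Si](C)(C)C(C)(C)C | intermediate
22 | (Z)-4-(tert-butyldimethylsilyloxy)-2-methylbut-2-enoic acid | OC(=O)/C(C)=C\CO[Si](C)(C)C(C)(C)C | intermediate
23 | (Z)-4-(tert-butyldimethylsilyloxy)-2-methylbut-2-enoic 2,4,6-trichlorobenzoic anhydride | O=C(OC(=O)/C(C)=C\CO[Si](C)(C)C(C)(C)C)c1c(Cl)cc(Cl)cc1Cl | intermediate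
24 | (1R,3S,6S,7R,8R,10S,4Z)-3-(tert-butyldimethylsilyloxy)-8-{[(Z)-4-(tert-butyldimethylsilyloxy)-2-methylbut-2-enoyl]oxy}-1,10-epoxygermacra-4,11(13)-dien-6,12-olide | C=C1C(=O)O[C@H]2/C=C(/C)[C@@H](O[Si](C)(C)C(C)(C)C)C[C@H]3O[C@@]3(C)C[C@@H](OC(=O)/C(C)=C\CO[Si](C)(C)C(C)(C)C)[C@@H]12 | intermediate
25 | (1R,3S,6S,7R,8R,10S,4Z)-1,10-epoxy-3-hydroxy-8-{[(Z)-4-hydroxy-2-methylbut-2-enoyl]oxy}germacra-4,11(13)-dien-6,12-olide | C=C1C(=O)O[C@H]2/C=C(/C)[C@@H](O)C[C@H]3O[C@@]3(C)C[C@@H](OC(=O)/C(C)=C\CO)[C@@H]12 | target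

**Step count**

Total: 13 steps. Longest linear sequence: 12 steps (steps 1–10, 12, 13); step 11 makes the side-chain acid.

**Three steps most likely to fail**

Step 8 (the proposed new cascade). It can fail by Lewis-acid rearrangement of the epoxide before cyclisation, by attack through the exocyclic allyl carbon (six-membered carbocycle), or by silyl enol ether formation at the new ketone. The fallback uses known reactions run as separate, isolated operations and sets out from 13. Indium powder in THF/water performs the aqueous Barbier allylation and gives the free cyclobutanol F1; cyclobutanols of this kind are the first stage of known indium-mediated two-carbon ring enlargements. F1 is then fragmented with Ti(OiPr)4 in CH2Cl2, a Lewis-acid-promoted epoxy-alcohol Grob fragmentation, to the hydroxy ketone F2. Silylation of F2 (TBSCl, imidazole, DMF) returns to the route at 16.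

Step 2. The allylic oxidation can give regioisomeric or over-oxidised ketones, and the deconjugation rests on an equilibrium. The fallback fixes the carbonyl position by a different, stepwise approach and sets out from 2. One olefin is epoxidised (mCPBA, 1 equiv, CH2Cl2, 0 °C) to the mono-epoxide F3. PhSeNa (from (PhSe)2 and NaBH4, EtOH) opens it at the secondary carbon to the hydroxy selenide F4. Oxidation with H2O2 and syn-elimination gives the tertiary allylic alcohol F5. Pyridinium chlorochromate, (C5H5NH)[CrO3Cl], in CH2Cl2 effects the 1,3-oxidative transposition and returns to the route at 3, which is equilibrated with DBU to 4 as in the second stage of step 2.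

Step 9. The reagent-controlled reduction of a medium-ring ketone may give the wrong C8 epimer or touch the α-methylene lactone. The fallback sets out from 16. Luche reduction (NaBH4, CeCl3·7H2O, MeOH, −78 °C) under substrate control gives the 8-epimeric alcohol F6, separated from any 17 formed. Mitsunobu inversion with formic acid (PPh3, DIAD, THF) gives the inverted formate F7. Mild methanolysis (NaHCO3, MeOH, 0 °C) returns to the route at 17.

**Further compounds**

F1 | step 8 | free tricyclic cyclobutanol corresponding to 15 (C8–OH) | C=C1C(=O)O[C@H]2[C@H]3[C@@]4(C)O[C@H]4C/C=C(/C)C[C@@]3(O)[C@@H]12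
F2 | step 8 | (3S,6S,7S,1(10)Z,4Z)-3-hydroxy-8-oxogermacra-1(10),4,11(13)-trien-6,12-olide | C=C1C(=O)O[C@H]2/C=C(/C)[C@@H](O)C/C=C(/C)CC(=O)[C@@H]12
F3 | step 2 | rac-(4Z)-1,5-dimethyl-9-oxabicyclo[6.1.0]non-4-ene (cis-epoxide, one enantiomer drawn) | C[C@]12CC/C=C(/C)CC[C@H]1O2
F4 | step 2 | rac-trans-(5Z)-1,5-dimethyl-2-(phenylselanyl)cyclooct-5-en-1-ol (one enantiomer drawn) | C[C@@]1(O)[C@@H]([Se]c2ccccc2)CC/C(C)=C\CC1
F5 | step 2 | rac-(2Z,5Z)-1,5-dimethylcycloocta-2,5-dien-1-ol (one enantiomer drawn) | C[C@@]1(O)/C=C\C/C(C)=C\CC1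
F6 | step 9 | (3S,6S,7R,8S,1(10)Z,4Z)-3-(tert-butyldimethylsilyloxy)-8-hydroxygermacra-1(10),4,11(13)-trien-6,12-olide | C=C1C(=O)O[C@H]2/C=C(/C)[C@@H](O[Si](C)(C)C(C)(C)C)C/C=C(/C)C[C@H](O)[C@@H]12
F7 | step 9 | (3S,6S,7R,8R,1(10)Z,4Z)-3-(tert-butyldimethylsilyloxy)-8-(formyloxy)germacra-1(10),4,11(13)-trien-6,12-olide | C=C1C(=O)O[C@H]2/C=C(/C)[C@@H](O[Si](C)(C)C(C)(C)C)C/C=C(/C)C[C@@H](OC=O)[C@@H]12
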